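**Retrosynthetic overview**
- Target 11 ← 10: the C4'–Br bond is made last, by electrophilic bromination para to the ether oxygen on the phenoxy ring.
- 10 ← phenol 4 + benzyne (from silyl triflate 5) + CBr4 (6). The strategy rests on the ether oxygen at C1' and the bromine at C2' sitting on adjacent carbons of the dibromophenoxy ring, so C1'–O and C2'–Br are formed together across an aryne triple bond.
- 4 ← 2 (Baeyer–Villiger oxidation, formate cleavage) ← 1 (O-methylation).
- No ring is formed: the methoxy ring comes from 1 and the phenoxy ring from 5.

Key step: step 3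

Assumption: the target has no stereocentre and is achiral, so "single enantiomer" carries no stereochemical requirement and no stereocontrol is planned.

**Step 1**
Reactants: 1 3,5-dibromo-2-hydroxybenzaldehyde (3,5-dibromosalicylaldehyde)
Product: 2 3,5-dibromo-2-methoxybenzaldehyde
Conditions: MeI, K2CO3, DMF, rt → 40 °C
Reagents that add atoms: iodomethane, CI
Why: Williamson ether synthesis; the phenol, acidified by the ortho-formyl group and two bromines, is deprotonated by carbonate and should be methylated at oxygen by SN2 on iodomethane, with the aldehyde and aryl bromides inert.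

**Step 2**
Reactants: 2 3,5-dibromo-2-methoxybenzaldehyde
Product: 4 3,5-dibromo-2-methoxyphenol, via 3,5-dibromo-2-methoxyphenyl formate 3 (not isolated)
Conditions: mCPBA, CH2Cl2, reflux; aq. Na2SO3/NaHCO3 wash; then Et3N (cat.), MeOH, rt
Reagents that add atoms: 3-chloroperoxybenzoic acid (mCPBA), OOC(=O)c1cccc(Cl)c1
Why: Baeyer–Villiger (Dakin-type) oxidation; the peracid adds to the aldehyde, the aryl group, assisted by the ortho-methoxy lone pair, should migrate to oxygen in the Criegee intermediate to give formate 3, and this activated ester is then cleaved by base-catalysed methanolysis.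

**Step 3**
Reactants: 4 3,5-dibromo-2-methoxyphenol; 5 2-(trimethylsilyl)phenyl trifluoromethanesulfonate; 6 carbon tetrabromide
Product: 10 1,5-dibromo-3-(2-bromophenoxy)-2-methoxybenzene, via potassium 3,5-dibromo-2-methoxyphenoxide 7 (not isolated), via benzyne 8 (not isolated), via 2-(3,5-dibromo-2-methoxyphenoxy)phenylpotassium 9 (not isolated)
Conditions: KH, THF, 0 °C → rt; then CBr4 (2.5 equiv), KF, 18-crown-6, slow addition of 5 (1.5 equiv), THF, 0 °C → rt; H2O quench
Reagents that add atoms: none
Why: Proposed new method: fluoride attacks silicon of 5 and triflate leaves to release benzyne 8, the preformed phenoxide 7 adds through oxygen to the strained triple bond (C1'–O), and the resulting ortho aryl anion 9 attacks a bromine of CBr4 in a halogenophilic substitution with tribromomethanide as leaving group (C2'–Br). The closest known reaction types are the fluoride-mediated O-arylation of phenols with silylaryl triflates and three-component aryne couplings in which a heteroatom nucleophile adds and the aryl anion is quenched by halogen transfer from a polyhalogenated donor. No ring is closed and no stereocentre is formed. Benzyne is symmetrical, so no regiochemical question arises at the aryne, and the ortho relation of oxygen and bromine follows from the mechanism. Bromine transfer must outrun protonation of 9, which is secured by deprotonating the phenol with KH (only H2 is released), by using THF in place of acetonitrile and by anhydrous KF/18-crown-6. The phenoxide must not be brominated itself, which is helped by its two deactivating ring bromines, by the much higher reactivity of CBr4 toward carbanions than toward phenoxides, and by slow addition of 5 so that benzyne stays dilute.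

**Step 4**
Reactants: 10 1,5-dibromo-3-(2-bromophenoxy)-2-methoxybenzene
Product: 11 1,5-dibromo-3-(2,4-dibromophenoxy)-2-methoxybenzene (target)
Conditions: Br2 (1.05 equiv), AcOH, rt → 40 °C
Reagents that add atoms: bromine, BrBr
Why: Electrophilic aromatic bromination; C4' is para to the ether oxygen on the ring carrying only one bromine and is unhindered, whereas on the methoxy ring C4 lies between two bromines, C6 is an ortho position flanked by Br and OAr, and the methoxy group has both ortho positions and its para position blocked, so one equivalent of bromine should go to C4'.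

**Compound list**
1 | 3,5-dibromo-2-hydroxybenzaldehyde (3,5-dibromosalicylaldehyde) | O=Cc1cc(Br)cc(Br)c1O | starting material
2 | 3,5-dibromo-2-methoxybenzaldehyde | COc1c(Br)cc(Br)cc1C=O | intermediate
3 | 3,5-dibromo-2-methoxyphenyl formate | COc1c(Br)cc(Br)cc1OC=O | intermediate
4 | 3,5-dibromo-2-methoxyphenol | COc1c(Br)cc(Br)cc1O | intermediate
5 | 2-(trimethylsilyl)phenyl trifluoromethanesulfonate | C[Si](C)(C)c1ccccc1OS(=O)(=O)C(F)(F)F | starting material
6 | carbon tetrabromide | BrC(Br)(Br)Br | starting material
7 | potassium 3,5-dibromo-2-methoxyphenoxide | COc1c(Br)cc(Br)cc1[O-].[K+] | intermediate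
8 | benzyne | C1#CC=CC=C1 | intermediate
9 | 2-(3,5-dibromo-2-methoxyphenoxy)phenylpotassium | COc1c(Br)cc(Br)cc1Oc1ccccc1[K] | intermediate
10 | 1,5-dibromo-3-(2-bromophenoxy)-2-methoxybenzene | COc1c(Br)cc(Br)cc1Oc1ccccc1Br | intermediate
11 | 1,5-dibromo-3-(2,4-dibromophenoxy)-2-methoxybenzene | COc1c(Br)cc(Br)cc1Oc1ccc(Br)cc1Br | target

**Total step count:** 4
**Longest linear sequence:** 4 steps (1 → 2 → 4 → 10 → 11)

**Steps most likely to fail**

1. Step 3 (proposed new method). Protonation of the aryl anion by adventitious proton sources may outrun bromine transfer. Bromide and tribromomethanide released from CBr4 may consume benzyne. The phenoxide may be ring-brominated by CBr4 before it meets the aryne. Fallback with known chemistry, setting out from phenol 4: SNAr on 1-fluoro-2-nitrobenzene (K2CO3, DMF, 80 °C) should give 1,5-dibromo-2-methoxy-3-(2-nitrophenoxy)benzene F1. Reduction that spares aryl bromides (Fe, NH4Cl, EtOH/H2O, 80 °C) should give 2-(3,5-dibromo-2-methoxyphenoxy)aniline F2. Diazotisation (NaNO2, 48% HBr, MeCN/H2O, 0 °C) forms 2-(3,5-dibromo-2-methoxyphenoxy)benzenediazonium bromide F3, which is treated in the same flask with CuBr (Sandmeyer reaction). This returns to the route at compound 10.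

2. Step 4. Bromination may be unselective between the two rings (attack at C6 of the methoxy ring) or between para and ortho positions (C6'), and a second bromination may follow, giving mixtures of closely related polybromides. Fallback, setting out from phenol 4, with the C4' bromine carried in with the arylating partner: SNAr on 4-bromo-1-fluoro-2-nitrobenzene (K2CO3, DMF, 80 °C) should give 1,5-dibromo-3-(4-bromo-2-nitrophenoxy)-2-methoxybenzene F4. Reduction (Fe, NH4Cl, EtOH/H2O) should give 5-bromo-2-(3,5-dibromo-2-methoxyphenoxy)aniline F5. Diazotisation (NaNO2, HBr, MeCN/H2O, 0 °C) to 5-bromo-2-(3,5-dibromo-2-methoxyphenoxy)benzenediazonium bromide F6 and Sandmeyer bromination with CuBr place bromine at C2' unambiguously. This returns to the route at target 11.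

3. Step 2. In the Criegee intermediate, hydride migration may compete with aryl migration because the two bromines make the ring a poorer migrating group, which would divert material to the carboxylic acid. Fallback, setting out from aldehyde 2, which removes the migrating hydrogen: MeMgBr (THF, −78 → 0 °C) should give racemic 1-(3,5-dibromo-2-methoxyphenyl)ethanol F7. Dess–Martin oxidation should give 1-(3,5-dibromo-2-methoxyphenyl)ethanone F8. Baeyer–Villiger oxidation (mCPBA, TFA, CH2Cl2), in which only aryl or methyl can migrate and aryl is far preferred, should give 3,5-dibromo-2-methoxyphenyl acetate F9. Methanolysis (K2CO3, MeOH, rt) returns to the route at compound 4.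

**Further compounds**
F1 | step 3 | 1,5-dibromo-2-methoxy-3-(2-nitrophenoxy)benzene | COc1c(Br)cc(Br)cc1Oc1ccccc1[N+](=O)[O-]
F2 | step 3 | 2-(3,5-dibromo-2-methoxyphenoxy)aniline | COc1c(Br)cc(Br)cc1Oc1ccccc1N
F3 | step 3 | 2-(3,5-dibromo-2-methoxyphenoxy)benzenediazonium bromide | COc1c(Br)cc(Br)cc1Oc1ccccc1[N+]#N.[Br-]
F4 | step 4 | 1,5-dibromo-3-(4-bromo-2-nitrophenoxy)-2-methoxybenzene | COc1c(Br)cc(Br)cc1Oc1ccc(Br)cc1[N+](=O)[O-]
F5 | step 4 | 5-bromo-2-(3,5-dibromo-2-methoxyphenoxy)aniline | COc1c(Br)cc(Br)cc1Oc1ccc(Br)cc1N
F6 | step 4 | 5-bromo-2-(3,5-dibromo-2-methoxyphenoxy)benzenediazonium bromide | COc1c(Br)cc(Br)cc1Oc1ccc(Br)cc1[N+]#N.[Br-]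
F7 | step 2 | 1-(3,5-dibromo-2-methoxyphenyl)ethanol (racemic) | COc1c(Br)cc(Br)cc1C(C)O
F8 | step 2 | 1-(3,5-dibromo-2-methoxyphenyl)ethanone | COc1c(Br)cc(Br)cc1C(C)=O
F9 | step 2 | 3,5-dibromo-2-methoxyphenyl acetate | COc1c(Br)cc(Br)cc1OC(C)=O
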